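**Retrosynthetic overview**

1. The route rests on the five-membered ring C1–C8–C5–C6–C7 of the bicyclo[3.2.1]octane: a C8 ketone next to quaternary C1 (allyl, C2), with the C7 methyl beside C1 and trans to the C6 aryl group. This is the pattern left by methyl conjugate addition to a 2-allyl-4-arylcyclopentenone followed by capture of the enolate at C1.
2. The C4 carbinol comes from Luche reduction of the 4,8-dione. The six-membered ring C1–C2–C3–C4–C5–C8 is opened at C2=C3 by an intramolecular aldol condensation between a C1 formyl group and a C5 methoxyacetyl group.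
3. At C5 the acyl group is introduced first and oxygen second (anti to the C6 aryl group), then O-methylation. C2 is carried as a silyl-protected CH2OH.
4. The C7–CH3 and C1–C2 bonds are made together: Me2CuLi adds to enone 12 and the C1 enolate is trapped with formaldehyde.
5. Enone 12 comes from silyloxy enone 4 by aryl conjugate addition, silanol elimination, 2-iodination and Stille allylation. Ring order: the cyclopentane ring is bought in 4; the six-membered ring closes in step 13.

Key step: step 6

Remarks on the chemistry: atom labels C1–C8 are those of the target bicyclo[3.2.1]octane. The phenol is carried as its triisopropylsilyl (TIPS) ether so that it survives the amide-base steps and the mild acid of step 11. Enolates made by simple deprotonation in steps 8 and 9 are treated as ionised forms of 18 and 20 and are not numbered.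

**Route**

Step 1
Reactants: 1 4-bromo-2-methoxyphenol; 2 chlorotriisopropylsilane
Product: 3 (4-bromo-2-methoxyphenoxy)triisopropylsilane
Conditions: i-Pr3SiCl, imidazole, DMF, rt
Reagents that add atoms: chlorotriisopropylsilane, CC(C)[Si](Cl)(C(C)C)C(C)C
Why: O-silylation of a phenol gives an aryl silyl ether that tolerates magnesium, organocopper reagents and amide bases and is cleaved by fluoride at the end.

Step 2
Reactants: 3 (4-bromo-2-methoxyphenoxy)triisopropylsilane; 4 (S)-4-(tert-butyldimethylsilyloxy)cyclopent-2-en-1-one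
Product: 7 (3R,4S)-4-(tert-butyldimethylsilyloxy)-3-[3-methoxy-4-(triisopropylsilyloxy)phenyl]cyclopentan-1-one, via arylmagnesium bromide 5 (not isolated), via trimethylsilyl enol ether 6 (not isolated)
Conditions: 3, Mg, THF, 50 °C; then CuBr·SMe2 (10 mol%), Me3SiCl, 4, THF, −78 °C; 1 M HCl, THF, 0 °C
Reagents that add atoms: aryl bromide 3 (delivered as Grignard reagent 5), COc1cc(Br)ccc1O[Si](C(C)C)(C(C)C)C(C)C
Why: Copper-catalysed (monovalent copper), Me3SiCl-accelerated 1,4-addition of the aryl Grignard reagent occurs anti to the C4 silyloxy group and sets the aryl-bearing centre trans to it, while trapping as silyl enol ether 6 prevents premature β-elimination before the acidic work-up releases the ketone.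

Step 3
Reactants: 7 (3R,4S)-4-(tert-butyldimethylsilyloxy)-3-arylcyclopentan-1-one
Product: 8 (S)-4-[3-methoxy-4-(triisopropylsilyloxy)phenyl]cyclopent-2-en-1-one
Conditions: DBU, CH2Cl2, 0 °C, short contact time
Reagents that add atoms: none
Why: E1cB β-elimination of silanolate from the β-silyloxy ketone gives the conjugated enone without touching the aryl-bearing stereocentre, and the cold, brief exposure to base limits γ-deprotonation at the benzylic position.

Step 4
Reactants: 8 (S)-4-arylcyclopent-2-en-1-one; 9 iodine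
Product: 10 (S)-2-iodo-4-[3-methoxy-4-(triisopropylsilyloxy)phenyl]cyclopent-2-en-1-one
Conditions: I2, pyridine/CH2Cl2, 0 °C → rt
Reagents that add atoms: iodine, II
Why: Johnson α-iodination of an enone (pyridine conjugate addition, iodination of the enolate, loss of pyridine) places iodine at C2 and leaves the stereocentre untouched.

Step 5
Reactants: 10 (S)-2-iodo-4-arylcyclopent-2-en-1-one; 11 allyltributylstannane
Product: 12 (S)-2-allyl-4-[3-methoxy-4-(triisopropylsilyloxy)phenyl]cyclopent-2-en-1-one
Conditions: Pd(PPh3)4 (5 mol%), CuI (10 mol%), DMF, 40 °C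
Reagents that add atoms: allyltributylstannane, C=CC[Sn](CCCC)(CCCC)CCCC
Why: Stille coupling (oxidative addition of zerovalent palladium into the C–I bond, allyl transfer from tin, reductive elimination) installs the allyl group on the enone α-carbon, and the mild temperature should keep the allyl double bond out of conjugation.

Step 6
Reactants: 12 (S)-2-allyl-4-arylcyclopent-2-en-1-one; 13 lithium dimethylcuprate; 14 formaldehyde
Product: 16 (2R,3R,4S)-2-allyl-2-(hydroxymethyl)-4-[3-methoxy-4-(triisopropylsilyloxy)phenyl]-3-methylcyclopentan-1-one, via lithium enolate 15 (not isolated)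
Conditions: Me2CuLi (from CuI, MeLi), Et2O, −78 → −20 °C; then monomeric CH2O (from cracked paraformaldehyde, in THF), −78 °C; aq. NH4Cl at −78 °C
Reagents that add atoms: lithium dimethylcuprate, [Li+].C[Cu-]C; formaldehyde, C=O
Why: The cuprate forms a π-complex with the enone and adds oxidatively at C7 to a trivalent copper β-adduct whose reductive elimination makes the C7–CH3 bond and leaves the regiodefined C1=C8 lithium enolate 15, which then adds to monomeric formaldehyde to make the C1–C2 bond; the closest known reaction type is the three-component coupling of cyclopentenones (organocopper conjugate addition with aldehyde trapping of the enolate), formaldehyde capture included. No ring is closed in this step. C7 is controlled by the adjacent C6 aryl group, the methyl being delivered to the enone face anti to it (6,7-trans). Quaternary C1 is controlled by the new C7 methyl, which should sit pseudoaxially beside the enolate carbon to relieve allylic strain with the C1 allyl group, so formaldehyde approaches anti to it and the allyl group is left cis to methyl. The step needs these two substrate-controlled facial selectivities and carbon capture at C1 only, which is secured because the conjugate addition generates a single enolate that cannot equilibrate at −78 °C; the cold quench guards against retro-aldol loss of formaldehyde.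

Step 7
Reactants: 16 key-step hydroxymethyl ketone; 17 chlorotriethylsilane
Product: 18 (2R,3R,4S)-2-allyl-4-[3-methoxy-4-(triisopropylsilyloxy)phenyl]-3-methyl-2-[(triethylsilyloxy)methyl]cyclopentan-1-one
Conditions: Et3SiCl, imidazole, CH2Cl2, 0 °C
Reagents that add atoms: chlorotriethylsilane, CC[Si](Cl)(CC)CC
Why: Silylation of the primary alcohol masks the β-hydroxy ketone against retro-aldol cleavage in the enolate steps, and the alkyl triethylsilyl ether can later be removed by mild aqueous acid that leaves the aryl TIPS ether intact.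

Step 8
Reactants: 18 triethylsilyl ether; 19 N,2-dimethoxy-N-methylacetamide
Product: 20 C5-(2-methoxyacetyl) derivative of 18 (1,3-diketone, mixture of C5 epimers and enol tautomers; other centres as in 18)
Conditions: LiN(SiMe3)2, THF, −78 °C; then 19, −78 → 0 °C; aq. NH4Cl
Reagents that add atoms: N,2-dimethoxy-N-methylacetamide, COCC(=O)N(C)OC
Why: Because C1 is quaternary the ketone can be deprotonated only at C5, and Claisen-type C-acylation of that lithium enolate by the Weinreb amide passes through a chelated tetrahedral adduct that releases the β-diketone only on work-up; C5 stays epimerisable and is fixed in step 9.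

Step 9
Reactants: 20 β-diketone; 21 trans-3-phenyl-2-(phenylsulfonyl)oxaziridine (racemic Davis reagent)
Product: 22 (2R,3R,4S,5S)-2-allyl-5-hydroxy-5-(2-methoxyacetyl)-4-[3-methoxy-4-(triisopropylsilyloxy)phenyl]-3-methyl-2-[(triethylsilyloxy)methyl]cyclopentan-1-one (hydroxyl trans to aryl)
Conditions: KN(SiMe3)2, THF, −78 °C; then 21, −78 → −20 °C; aq. NH4Cl
Reagents that add atoms: Davis oxaziridine, O=S(=O)(c1ccccc1)N1OC1c1ccccc1
Why: Davis hydroxylation of the planar β-diketone enolate should deliver oxygen to the C5 face anti to the adjacent C6 aryl group, which leaves the methoxyacetyl group cis to the aryl group and to the C1 CH2O arm, while the allyl alkene and the arene are not attacked by the oxaziridine.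

Step 10
Reactants: 22 tertiary alcohol; 23 iodomethane
Product: 24 (2R,3R,4S,5S)-2-allyl-5-methoxy-5-(2-methoxyacetyl)-4-[3-methoxy-4-(triisopropylsilyloxy)phenyl]-3-methyl-2-[(triethylsilyloxy)methyl]cyclopentan-1-one
Conditions: MeI, Ag2O, 4 Å molecular sieves, MeCN, 40 °C, dark
Reagents that add atoms: iodomethane, CI
Why: Purdie methylation alkylates the acidic tertiary hydroxyl under non-nucleophilic conditions that should avoid retro-Claisen cleavage of the non-enolisable 1,3-diketone, and no stereocentre changes.

Step 11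
Reactants: 24 methyl ether
Product: 25 (2R,3R,4S,5S)-2-allyl-2-(hydroxymethyl)-5-methoxy-5-(2-methoxyacetyl)-4-[3-methoxy-4-(triisopropylsilyloxy)phenyl]-3-methylcyclopentan-1-one
Conditions: AcOH/THF/H2O (3:1:1), rt
Reagents that add atoms: none
Why: Mild acid hydrolysis removes the primary alkyl triethylsilyl ether while the aryl TIPS ether, which is far more stable to acid, is retained.

Step 12
Reactants: 25 primary alcohol
Product: 26 (2R,3R,4S,5S)-2-allyl-2-formyl-5-methoxy-5-(2-methoxyacetyl)-4-[3-methoxy-4-(triisopropylsilyloxy)phenyl]-3-methylcyclopentan-1-one (ring numbering as in 16)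
Conditions: Dess–Martin periodinane, CH2Cl2, 0 °C → rt; used without delay
Reagents that add atoms: none
Why: Dess–Martin oxidation converts the primary alcohol into the aldehyde under neutral, non-nucleophilic conditions that should not deformylate the non-enolisable β-keto aldehyde.

Step 13
Reactants: 26 keto aldehyde
Product: 27 (1R,5S,6S,7R)-1-allyl-3,5-dimethoxy-6-[3-methoxy-4-(triisopropylsilyloxy)phenyl]-7-methylbicyclo[3.2.1]oct-2-ene-4,8-dione
Conditions: dibenzylammonium trifluoroacetate (Bn2NH2+ CF3CO2−), 4 Å molecular sieves, benzene, 60 °C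
Reagents that add atoms: none
Why: Intramolecular aldol condensation, in which the only enolisable position (C3, the OCH3-bearing methylene of the C5 acyl group) adds to the C2 formyl group held cis on C1 (6-enolendo-exo-trig closure of ring C1–C2–C3–C4–C5–C8) and water is lost to give the non-bridgehead C2=C3 enol ether; the weakly acidic ammonium carboxylate avoids free alkoxide intermediates that could fragment the C1–C2 bond.

Step 14
Reactants: 27 enedione
Product: 28 (1R,4S,5R,6S,7R)-1-allyl-4-hydroxy-3,5-dimethoxy-6-[3-methoxy-4-(triisopropylsilyloxy)phenyl]-7-methylbicyclo[3.2.1]oct-2-en-8-one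
Conditions: NaBH4, CeCl3·7H2O, MeOH, −78 °C
Reagents that add atoms: none
Why: Luche 1,2-reduction should take the conjugated C4 carbonyl in preference to the C8 ketone flanked by two quaternary carbons, with hydride approaching C4 from the face syn to the C8 bridge and away from the endo C6 aryl group, so that the hydroxyl ends on the side of the C6–C7 bridge.

Step 15
Reactants: 28 TIPS-protected target
Product: 29 (1R,4S,5R,6S,7R)-1-allyl-4-hydroxy-6-(4-hydroxy-3-methoxyphenyl)-3,5-dimethoxy-7-methylbicyclo[3.2.1]oct-2-en-8-one (target)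
Conditions: Bu4NF, AcOH, THF, 0 °C
Reagents that add atoms: none
Why: Fluoride cleaves the aryl silyl ether rapidly, and buffering with acetic acid should prevent base-induced retro-aldol opening of the C4–C5 bond and spare the enol ether.

**Compound list**

1 | 4-bromo-2-methoxyphenol | COc1cc(Br)ccc1O | starting material
2 | chlorotriisopropylsilane | CC(C)[Si](Cl)(C(C)C)C(C)C | starting material
3 | (4-bromo-2-methoxyphenoxy)triisopropylsilane | COc1cc(Br)ccc1O[Si](C(C)C)(C(C)C)C(C)C | intermediate
4 | (S)-4-(tert-butyldimethylsilyloxy)cyclopent-2-en-1-one | O=C1C=C[C@@H](O[Si](C)(C)C(C)(C)C)C1 | starting material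
5 | [3-methoxy-4-(triisopropylsilyloxy)phenyl]magnesium bromide | COc1cc([Mg]Br)ccc1O[Si](C(C)C)(C(C)C)C(C)C | intermediate
6 | trimethylsilyl enol ether of 7 (aryl trans to OTBS) | C[Si](C)(C)OC1=C[C@H](c2ccc(O[Si](C(C)C)(C(C)C)C(C)C)c(OC)c2)[C@@H](O[Si](C)(C)C(C)(C)C)C1 | intermediate
7 | (3R,4S)-4-(tert-butyldimethylsilyloxy)-3-[3-methoxy-4-(triisopropylsilyloxy)phenyl]cyclopentan-1-one | O=C1C[C@H](c2ccc(O[Si](C(C)C)(C(C)C)C(C)C)c(OC)c2)[C@@H](O[Si](C)(C)C(C)(C)C)C1 | intermediate
8 | (S)-4-[3-methoxy-4-(triisopropylsilyloxy)phenyl]cyclopent-2-en-1-one | O=C1C=C[C@@H](c2ccc(O[Si](C(C)C)(C(C)C)C(C)C)c(OC)c2)C1 | intermediate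
9 | iodine | II | starting material
10 | (S)-2-iodo-4-[3-methoxy-4-(triisopropylsilyloxy)phenyl]cyclopent-2-en-1-one | O=C1C(I)=C[C@@H](c2ccc(O[Si](C(C)C)(C(C)C)C(C)C)c(OC)c2)C1 | intermediate
11 | allyltributylstannane | C=CC[Sn](CCCC)(CCCC)CCCC | starting material
12 | (S)-2-allyl-4-[3-methoxy-4-(triisopropylsilyloxy)phenyl]cyclopent-2-en-1-one | C=CCC1=C[C@@H](c2ccc(O[Si](C(C)C)(C(C)C)C(C)C)c(OC)c2)CC1=O | intermediate
13 | lithium dimethylcuprate (reagent, prepared from CuI and MeLi before use) | [Li+].C[Cu-]C | starting material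
14 | formaldehyde (monomeric) | C=O | starting material
15 | lithium 2-allyl-3-methyl-4-arylcyclopent-1-en-1-olate (methyl trans to aryl) | C=CCC1=C([O-])C[C@H](c2ccc(O[Si](C(C)C)(C(C)C)C(C)C)c(OC)c2)[C@H]1C.[Li+] | intermediate
16 | (2R,3R,4S)-2-allyl-2-(hydroxymethyl)-4-[3-methoxy-4-(triisopropylsilyloxy)phenyl]-3-methylcyclopentan-1-one | C=CC[C@@]1(CO)C(=O)C[C@H](c2ccc(O[Si](C(C)C)(C(C)C)C(C)C)c(OC)c2)[C@H]1C | intermediate
17 | chlorotriethylsilane | CC[Si](Cl)(CC)CC | starting material
18 | (2R,3R,4S)-2-allyl-4-aryl-3-methyl-2-[(triethylsilyloxy)methyl]cyclopentan-1-one | C=CC[C@@]1(CO[Si](CC)(CC)CC)C(=O)C[C@H](c2ccc(O[Si](C(C)C)(C(C)C)C(C)C)c(OC)c2)[C@H]1C | intermediate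
19 | N,2-dimethoxy-N-methylacetamide | COCC(=O)N(C)OC | starting material
20 | C5-(2-methoxyacetyl) derivative of 18 (C5 epimers and enol tautomers) | C=CC[C@@]1(CO[Si](CC)(CC)CC)C(=O)C(C(=O)COC)[C@H](c2ccc(O[Si](C(C)C)(C(C)C)C(C)C)c(OC)c2)[C@H]1C | intermediate
21 | trans-3-phenyl-2-(phenylsulfonyl)oxaziridine (racemic) | O=S(=O)(c1ccccc1)N1OC1c1ccccc1 | starting material
22 | (2R,3R,4S,5S)-2-allyl-5-hydroxy-5-(2-methoxyacetyl)-4-aryl-3-methyl-2-[(triethylsilyloxy)methyl]cyclopentan-1-one | C=CC[C@@]1(CO[Si](CC)(CC)CC)C(=O)[C@](O)(C(=O)COC)[C@H](c2ccc(O[Si](C(C)C)(C(C)C)C(C)C)c(OC)c2)[C@H]1C | intermediate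
23 | iodomethane | CI | starting material
24 | (2R,3R,4S,5S)-2-allyl-5-methoxy-5-(2-methoxyacetyl)-4-aryl-3-methyl-2-[(triethylsilyloxy)methyl]cyclopentan-1-one | C=CC[C@@]1(CO[Si](CC)(CC)CC)C(=O)[C@](OC)(C(=O)COC)[C@H](c2ccc(O[Si](C(C)C)(C(C)C)C(C)C)c(OC)c2)[C@H]1C | intermediate
25 | (2R,3R,4S,5S)-2-allyl-2-(hydroxymethyl)-5-methoxy-5-(2-methoxyacetyl)-4-aryl-3-methylcyclopentan-1-one | C=CC[C@@]1(CO)C(=O)[C@](OC)(C(=O)COC)[C@H](c2ccc(O[Si](C(C)C)(C(C)C)C(C)C)c(OC)c2)[C@H]1C | intermediate
26 | (2R,3R,4S,5S)-2-allyl-2-formyl-5-methoxy-5-(2-methoxyacetyl)-4-aryl-3-methylcyclopentan-1-one | C=CC[C@@]1(C=O)C(=O)[C@](OC)(C(=O)COC)[C@H](c2ccc(O[Si](C(C)C)(C(C)C)C(C)C)c(OC)c2)[C@H]1C | intermediate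
27 | (1R,5S,6S,7R)-1-allyl-3,5-dimethoxy-6-aryl-7-methylbicyclo[3.2.1]oct-2-ene-4,8-dione | C=CC[C@@]12C=C(OC)C(=O)[C@@](OC)(C1=O)[C@H](c1ccc(O[Si](C(C)C)(C(C)C)C(C)C)c(OC)c1)[C@H]2C | intermediate
28 | (1R,4S,5R,6S,7R)-1-allyl-4-hydroxy-3,5-dimethoxy-6-[3-methoxy-4-(triisopropylsilyloxy)phenyl]-7-methylbicyclo[3.2.1]oct-2-en-8-one | C=CC[C@@]12C=C(OC)[C@H](O)[C@@](OC)(C1=O)[C@H](c1ccc(O[Si](C(C)C)(C(C)C)C(C)C)c(OC)c1)[C@H]2C | intermediate
29 | (1R,4S,5R,6S,7R)-1-allyl-4-hydroxy-6-(4-hydroxy-3-methoxyphenyl)-3,5-dimethoxy-7-methylbicyclo[3.2.1]oct-2-en-8-one | C=CC[C@@]12C=C(OC)[C@H](O)[C@@](OC)(C1=O)[C@H](c1ccc(O)c(OC)c1)[C@H]2C | target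

("aryl" in the names of 18–27 is 3-methoxy-4-(triisopropylsilyloxy)phenyl.)

**Step count and risks**

Total step count: 15. Longest linear sequence: 15 steps (1 → 29).

Steps most likely to fail:

1. Step 6. The fully substituted, hindered enolate may be captured incompletely by formaldehyde: it can be protonated instead, the aldol can revert on warming, or the aldolate can react further with excess formaldehyde. The facial bias at C1 may also be too small, because the adjacent methyl and the more remote aryl group oppose each other. The fallback sets out from 12 and comes back at 16. The cuprate addition is run in the presence of Me3SiCl (THF, −78 °C, Et3N quench) and the trimethylsilyl enol ether F1 is isolated. F1 is then hydroxymethylated with commercial aqueous formaldehyde under Sc(OTf)3 catalysis in THF/H2O. This is a Mukaiyama-type aldol through an open transition state with no basic aldolate, and it should give 16 with the same anti-to-methyl approach.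

2. Step 13. Before dehydration the C1–C2 bond may fragment (deformylation, or formyl transfer by retro-aldol of the intermediate aldol), or the non-enolisable 1,3-diketone may be cleaved. The fallback sets out from 26 and comes back at 27. Soft enolisation at C3 with Bu2BOTf and i-Pr2NEt (CH2Cl2, −78 °C) triggers an intramolecular boron aldol whose boron aldolate resists retro-aldol cleavage. Work-up with pH 7 buffer and MeOH gives the bicyclic β-hydroxy ketone F2 (C2/C3 epimers). MsCl and Et3N (CH2Cl2, 0 °C) give the mesylate F3, and DBU (CH2Cl2, rt) eliminates it by an E1cB path to 27.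

3. Step 14. Hydride may be delivered to the strained C8 bridging carbonyl in competition with C4 (loss of site selectivity), or both carbonyls may be reduced. The fallback sets out from 27 and comes back at 29, and makes site selectivity irrelevant. Excess NaBH4 with CeCl3·7H2O (MeOH, −78 → 0 °C) reduces both carbonyls to the 4,8-diol F4. Et3SiCl and imidazole silylate only the less hindered allylic C4 hydroxyl to give the C4 triethylsilyl ether F5. Dess–Martin periodinane buffered with pyridine oxidises the C8 carbinol, which sits between two quaternary carbons, to the 8-ketone F6. Bu4NF with AcOH then removes both silyl ethers to give 29.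

**Further compounds**

F1 | step 6 | trimethylsilyl enol ether of the methyl adduct (2-allyl-3-methyl-4-aryl-1-(trimethylsilyloxy)cyclopent-1-ene, methyl trans to aryl) | C=CCC1=C(O[Si](C)(C)C)C[C@H](c2ccc(O[Si](C(C)C)(C(C)C)C(C)C)c(OC)c2)[C@H]1C
F2 | step 13 | 1-allyl-2-hydroxy-3,5-dimethoxy-6-aryl-7-methylbicyclo[3.2.1]octane-4,8-dione (C2/C3 epimers) | C=CC[C@@]12C(O)C(OC)C(=O)[C@@](OC)(C1=O)[C@H](c1ccc(O[Si](C(C)C)(C(C)C)C(C)C)c(OC)c1)[C@H]2C
F3 | step 13 | C2 methanesulfonate of F2 | C=CC[C@@]12C(OS(C)(=O)=O)C(OC)C(=O)[C@@](OC)(C1=O)[C@H](c1ccc(O[Si](C(C)C)(C(C)C)C(C)C)c(OC)c1)[C@H]2C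
F4 | step 14 | 1-allyl-3,5-dimethoxy-6-aryl-7-methylbicyclo[3.2.1]oct-2-ene-4,8-diol (C8 epimers) | C=CC[C@@]12C=C(OC)[C@H](O)[C@@](OC)(C1O)[C@H](c1ccc(O[Si](C(C)C)(C(C)C)C(C)C)c(OC)c1)[C@H]2C
F5 | step 14 | C4 triethylsilyl ether of F4 | C=CC[C@@]12C=C(OC)[C@H](O[Si](CC)(CC)CC)[C@@](OC)(C1O)[C@H](c1ccc(O[Si](C(C)C)(C(C)C)C(C)C)c(OC)c1)[C@H]2C
F6 | step 14 | C4 triethylsilyl ether of 28 (8-ketone) | C=CC[C@@]12C=C(OC)[C@H](O[Si](CC)(CC)CC)[C@@](OC)(C1=O)[C@H](c1ccc(O[Si](C(C)C)(C(C)C)C(C)C)c(OC)c1)[C@H]2C
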